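Locants used throughout: C1 is the acyl carbon; ring A is C2–C3–C4–C5–C6–C11; ring B is C6–C7–C8–C9–C10–C11; the dienyl chain is C12–C16; primed locants belong to the heterocycle. The β-face is the face of the C2 methyl group. Compound numbers are those of the steps.

## Analysis of the target

Compound 40 is a 3-acyltetramic acid in which the ketone carbon C1 joins C3′ of a (5S)-5-[(1R)-1-hydroxyethyl]pyrrolidine-2,4-dione (the L-threonine skeleton) to the quaternary C2 of a trans-fused octahydronaphthalene; ring A is the cyclohexene with C4=C5, ring B is saturated, C3 bears the (1E,3E)-penta-1,3-dienyl chain and C8 a methyl group. There are seven stereocentres: C2 (R), C3 (R), C6 (R), C8 (R) and C11 (S) on the carbocycle, C5′ (S) and C6′ (R) on the heterocycle. The hydrogen on C6 is β and that on C11 α (trans fusion); the C2 methyl is axial, C1 is equatorial on the α-face, and the C11–C10 bond, the C3 dienyl group and the C8 methyl all lie on the β-face, the C8 methyl being axial on ring B. The sensitive parts are the conjugated diene (acid, oxidants), the acidic, metal-binding tricarbonyl unit, C5′ (epimerised by base) and the side-chain hydroxyl (β-elimination), so the heterocycle is best made last. The difficulty lies in three contiguous stereocentres C3–C2–C11 around a quaternary carbon, in an axial and therefore less stable methyl on C8 far from any functional group, and in a C3 substituent that must sit syn to the axial C2 methyl, on the hindered face of the locked bicycle. The strategy rests on the fact that ring B carries nothing but the C8 methyl and is fused trans at C6 and C11: C7–C10 can be brought in as two three-carbon allyl units bonded to the β-carbon C11 and the α-carbon C6 of a ring A cyclohex-2-enone whose quaternary C2 already holds C1 as a bulky, inert orthoester. The C5 carbonyl that remains in ring A is then the handle for C8, for the C4=C5 alkene and for C3.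

## Retrosynthetic reasoning

Heterocycle. 40 is the desilylated form of 39. In 39 the C3′–C4′ bond is cut (Lacey–Dieckmann transform) to the β-ketoamide 38, and the N1′–C2′ amide bond of 38 is cut to the β-keto thioester 35 and the amino ester 37, the silyl ether of 36. The cuts are placed here because the tricarbonyl unit and C5′ are the most labile parts of the molecule and should exist for as few steps as possible. The forward ring closure must be fast enough that C5′ is not epimerised and the protected hydroxyl is not eliminated.

C1–C3′ bond. 35 is the oxidation product of 34, and 34 is cut between C1 and the future C3′ into aldehyde 32 and thioacetate 33. C1 hangs on a quaternary carbon flanked by two tertiary ones, so acyl substitution there would be slow. An aldehyde without α-hydrogen is the C1 electrophile that adds an enolate cleanly, and the missing oxidation state is restored in one step.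

C1 as orthoester. 32 is traced through 31 and 30 to orthoester 29. No skeletal bond is cut; C1 stays at the acid oxidation level, masked as the bicyclic orthoester, from 9 to 29. This gives a C1 group as large as a tert-alkyl group, which the key step needs, and one that is inert to hydride reagents, organolithium reagents, enolate chemistry and palladium.

Diene. 29 is cut at C13–C14 into iodoalkene 27 and boronic acid 28, and 27 at C12=C13 back to aldehyde 26. The chain is assembled on C12 rather than attached whole to C3, because a single carbon can be delivered to C3 intramolecularly (next paragraph) and a five-carbon nucleophile cannot. The forward reactions must set both alkenes E under conditions that do not enolise 26.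

C3–C12 bond. 26 derives from alcohol 25, and 25 is cut at C3–C12 with allylic transposition to the stannylmethyl ether 23, made from allylic alcohol 21 and 22. An external nucleophile at C3 of the locked bicycle would enter anti to the axial C2 methyl, from the α-face, and give the C3 epimer. An anti-selective allylic substitution from a 5α leaving group would have to pass that same methyl group. A [2,3]-shift from an oxygen on the β-face of C5 moves carbon suprafacially to the β-face of C3 and creates the C4=C5 alkene in the same step.

Enone. 21 comes from enone 20, and 20 from ketone 18 through 19. No C–C bond is cut; the unsaturation is introduced next to the C5 carbonyl so that its reduction gives an allylic alcohol. The reduction must give the 5β (pseudo-equatorial) alcohol, which is what axial hydride attack delivers.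

C8. 18 is the oxidation product of 17, and 17 results from hydrogenation of the C8=C9 alkene of 16, the axial alcohol of 15. The C8–H bond is made by a directed process because the wanted methyl is axial. The axial 5α-hydroxyl is the only heteroatom near ring B and lies on the face from which hydrogen must come.

Ring B. 15 is cut at C8=C9 to diene 14 (ring-closing metathesis transform). This removes ring B and leaves two three-carbon chains on C6 and C11.

Key disconnection. 14 is cut at C10–C11 and C6–C7 to enone 9, allyl donor 10 and allylic iodide 11, through 12 and 13. Both bonds lie at carbons activated by the C5 carbonyl (β and α), and C11 is next to C2, whose large and small substituents can decide its configuration; C6 then follows from C11. All four new carbons of ring B come from two commercial three-carbon reagents and two stereocentres are set in one operation. The forward reaction must give conjugate rather than carbonyl addition, attack anti to the orthoester, and trans alkylation at C6 and not at C4.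

Ring A. 9 is the rearrangement product of ester 8, made from acid 6 and alcohol 7. 6 is the oxidation product of 5, which is cut by a Diels–Alder transform at the two ring bonds that flank the carbonyl-bearing side of the quaternary carbon into diene 1 and enal 2, through 3 and 4. C2, the only stereocentre, is set by the catalyst, and every later centre is derived from it.

## Alternatives that were turned down

Alternative 1: Both rings are opened at once by cutting C6–C11 and C7–C8 of the octalone A1. Its precursor is the open-chain trienone A2: a vinyl ketone (C5–C7) tethered through C4 and C3 to the quaternary C2, which carries the (E,E)-diene C11–C8. In the forward direction A2 undergoes an intramolecular Diels–Alder reaction with the activating carbonyl inside the tether.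
- For: two rings and the centres C6, C8 and C11 are formed in one step. The axial C8 methyl follows directly from the E,E geometry and suprafacial addition, with no separate reduction. C6, α to the ketone, can be corrected by enolisation if the cis-fused adduct forms. On these points it is stronger than the chosen route, which needs a metathesis and a three-step directed hydrogenation for the same result.
- Against: A2 must already contain the vicinal quaternary/tertiary pair C2/C3 in an open chain, where neither centre has a ring to lean on. The diene face is chosen only by the difference between a methyl and a silyloxymethyl arm on C2. The vinyl ketone is prone to polymerisation. C3 of A1 bears only a protected hydroxymethyl group, so the diene and C1 still need the same late redox steps.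
- In its place the chosen strategy offers a quaternary centre made catalytically at the outset and stereocentres that are each set on a ring.

Alternative 2: Ring A is cut at C2–C11 and C3–C4 of the octalin aldehyde A3, the adduct of the vinylcyclohexene A4 and methacrolein A5 (the same compound as 2). In the forward direction a chiral oxazaborolidinium Lewis acid activates A5, which adds to A4 in the exo mode (formyl exo, the usual preference of α-substituted acroleins), placing the C2 methyl cis to C10.
- For: it is the shortest construction of the bicyclic core, convergent, with quaternary C2 and C11 set in one catalytic step. In step economy up to the bicycle it is clearly ahead of the chosen route.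
- Against: A3 has no functional group at C3, an unactivated methylene next to the quaternary carbon, and its alkene lies at C5=C6. The C6 hydrogen, the C4=C5 alkene and the C3 dienyl group would all have to be introduced afterwards from that one alkene, and trans-selective delivery of hydrogen to C6 is not assured. The relation between C8 and C11 depends on which face of A4 reacts, under a remote methyl group that may oppose the catalyst. A4 itself needs a regiodefined, enantiopure diene preparation.
- The chosen route is longer to the bicycle but leaves the C5 carbonyl in ring A, the handle from which C8, C4=C5 and C3 are reached.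

Alternative 3: The C2–C3 bond of the ring A acid A6 is cut. A6 arises from the silyl ketene acetal of the trans-fused lactone A7, whose ring oxygen joins C5 to the carboxyl carbon on C2 and whose C5 bears an (E)-alkenyl chain. In the forward direction A7 is enolised and silylated, and an Ireland–Claisen rearrangement through a boat transition state contracts the lactone to the carbocycle, forms C2–C3 and leaves the C4=C5 alkene.
- For: the most hindered bond of the molecule is made intramolecularly. C2 and C3 are set together and stereospecifically, with the C3 substituent cis to the axial group on C2. This is the very relation for which the chosen route needs a separate [2,3]-shift, so on C3 this alternative is the stronger one.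
- Against: the axial group that results on C2 is a carboxyl and must be reduced to methyl over several steps while the other arm is oxidised to C1. A7 requires ring B with C6, C8 (axial methyl), C11 and the C5 carbinol all in place beforehand, with no ring A functionality to help with C8. Two protected hydroxymethyl groups remain to be elaborated.
- The chosen strategy instead starts from a ring A in which C2 already carries methyl and C1 in their final pattern, and builds ring B from commercial three-carbon reagents.

Key step: step 5

Assumption: in step 1 the antipode of the TADDOL catalyst is the one that gives the (S)-configured quaternary centre of 5 (both antipodes are commercial); the sense of induction is to be confirmed on 5 before going on.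

## Route

Step 1
Reactants: 1 (E)-3-(tert-butyldimethylsilyloxy)-N,N-dimethylbuta-1,3-dien-1-amine; 2 methacrolein
Product: 5 (S)-4-(hydroxymethyl)-4-methylcyclohex-2-en-1-one, via cycloadduct aldehyde 3 (not isolated), via amino alcohol 4 (not isolated)
Conditions: tetra(1-naphthyl)-TADDOL (20 mol%), toluene, −80 °C; LiAlH4, Et2O, −78 °C → rt, aqueous work-up; aq. HF, MeCN, rt
Reagents that add atoms: none
Why: Diels–Alder reaction under hydrogen-bond catalysis: the diol activates the aldehyde of 2 and shields one of its faces, and the nucleophilic terminus of the amino diene bonds to the CH2 of 2, so the quaternary carbon (the future C2) is set by the catalyst. Hydride reduction turns the aldehyde into the alcohol, and HF cleaves the silyl enol ether and eliminates dimethylamine to unveil the enone.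

Step 2
Reactants: 5 (S)-4-(hydroxymethyl)-4-methylcyclohex-2-en-1-one
Product: 6 (S)-1-methyl-4-oxocyclohex-2-ene-1-carboxylic acid
Conditions: TEMPO (cat.), PhI(OAc)2, MeCN/H2O, rt
Reagents that add atoms: water, O
Why: Oxoammonium (TEMPO) oxidation of the primary alcohol through the aldehyde hydrate to the acid; the enone and the quaternary centre are not affected.

Step 3
Reactants: 6 (S)-1-methyl-4-oxocyclohex-2-ene-1-carboxylic acid; 7 (3-methyloxetan-3-yl)methanol
Product: 8 (3-methyloxetan-3-yl)methyl (S)-1-methyl-4-oxocyclohex-2-ene-1-carboxylate
Conditions: DCC, DMAP, CH2Cl2, 0 °C → rt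
Reagents that add atoms: none
Why: Steglich esterification; carbodiimide activation avoids the acid that would open the oxetane.

Step 4
Reactants: 8 (3-methyloxetan-3-yl)methyl (S)-1-methyl-4-oxocyclohex-2-ene-1-carboxylate
Product: 9 (S)-4-methyl-4-(4-methyl-2,6,7-trioxabicyclo[2.2.2]octan-1-yl)cyclohex-2-en-1-one
Conditions: BF3·OEt2 (0.25 equiv), CH2Cl2, −15 °C → rt; Et3N
Reagents that add atoms: none
Why: Lewis-acid-induced rearrangement of an oxetanylmethyl ester: the ester carbonyl opens the activated oxetane and the resulting zwitterion collapses to the bridged orthoester. The cage makes C1 as large as a tert-alkyl group and inert to bases, hydrides and organometallic reagents.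

Step 5
Reactants: 9 (S)-4-methyl-4-(4-methyl-2,6,7-trioxabicyclo[2.2.2]octan-1-yl)cyclohex-2-en-1-one; 10 allylmagnesium bromide; 11 3-iodo-2-methylprop-1-ene
Product: 14 (2S,3S,4S)-3-allyl-4-methyl-2-(2-methylallyl)-4-(4-methyl-2,6,7-trioxabicyclo[2.2.2]octan-1-yl)cyclohexan-1-one, via silyl enol ether 12 (not isolated), via lithium enolate 13 (not isolated)
Conditions: CuBr·SMe2, Me3SiCl, THF, −78 °C; evaporate; MeLi, THF, 0 °C; DMPU, −78 → 0 °C
Reagents that add atoms: none
Why: The allylcopper reagent formed from 10 and CuBr·SMe2 forms a π-complex with the enone of 9 and transfers allyl to C11 (oxidative addition to a trivalent copper intermediate, then reductive elimination) while Me3SiCl traps the enolate as the silyl enol ether 12; MeLi then cleaves the O–Si bond to the regiodefined lithium enolate 13, which the allylic iodide 11 alkylates at C6 by SN2 displacement. The closest known reaction type is the copper-mediated conjugate addition to 4,4-disubstituted cyclohex-2-enones with silyl trapping, followed by regiospecific allylation of the regenerated enolate (three-component coupling). No ring is closed: the C10–C11 and C6–C7 bonds are both exocyclic and ring B is closed only in step 6. C11 is controlled by C2: the nucleophile bonds to the β-carbon axially, anti to the pseudo-axial substituent of the neighbouring quaternary carbon, and of the two half-chairs the one with the orthoester cage pseudo-axial is the reactive one, because the other would place the incoming copper gauche to the cage; allyl therefore enters trans to C1 and cis to the methyl group. C6 is controlled by the new C11 substituent: in the enolate the allyl group is pseudo-axial and the electrophile comes from the opposite face, which gives the 6,11-trans product; this is also the thermodynamic isomer (both chains equatorial after ring flip, methyl axial), and C6 can be equilibrated by base if needed. The step needs 1,4- instead of 1,2-addition of the allyl metal, which the copper and silyl chloride combination secures; face selectivity at C11, which rests on the size difference between the cage and methyl; and alkylation at C6 instead of C4, which rests on generating the enolate from 12 without proton exchange and on the high reactivity of the allylic iodide at low temperature.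

Step 6
Reactants: 14 (2S,3S,4S)-3-allyl-4-methyl-2-(2-methylallyl)-4-(4-methyl-2,6,7-trioxabicyclo[2.2.2]octan-1-yl)cyclohexan-1-one
Product: 15 trans-fused octalone (C5 ketone; C8=C9 alkene with methyl on C8; orthoester on C2)
Conditions: second-generation Grubbs catalyst RuCl2(=CHPh)(H2IMes)(PCy3) (5 mol%), CH2Cl2, 40 °C
Reagents that add atoms: none
Why: Ring-closing metathesis of a monosubstituted with a 1,1-disubstituted alkene; the two chains are trans-diequatorial on C6 and C11, so the six-membered ring closes to the trans-fused octalin with the trisubstituted C8=C9 alkene and loss of ethene.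

Step 7
Reactants: 15 trans-fused octalone
Product: 16 5α-alcohol (axial hydroxyl on C5 trans to the C6 hydrogen; C8=C9 alkene)
Conditions: LiBH(s-Bu)3, THF, −78 °C; NaOH, H2O2, 0 °C
Reagents that add atoms: none
Why: Reduction with a bulky trialkylborohydride: equatorial attack from the β-face avoids the axial hydrogens on C3 and C11 and gives the axial 5α-alcohol, which is the anchor for step 8.

Step 8
Reactants: 16 5α-alcohol
Product: 17 saturated 5α-alcohol with 8β (axial) methyl
Conditions: [Ir(cod)(PCy3)(py)]PF6 (5 mol%), H2 (1 atm), CH2Cl2, rt
Reagents that add atoms: none
Why: Hydroxyl-directed hydrogenation: the axial 5α-oxygen, syn-axial to C7, binds the cationic iridium centre and delivers hydrogen to the α-face of C8=C9, so the C8 methyl is pushed into the β (axial) position. Undirected approach should also be easier from the α-face, because the axial C2 methyl screens the β-face.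

Step 9
Reactants: 17 saturated 5α-alcohol
Product: 18 trans-decalone (C5 ketone; 8β-methyl; orthoester on C2)
Conditions: Dess–Martin periodinane, pyridine, CH2Cl2, rt
Reagents that add atoms: none
Why: Buffered Dess–Martin oxidation returns the C5 ketone without touching the orthoester; C6 keeps the more stable trans fusion.

Step 10
Reactants: 18 trans-decalone
Product: 20 ring A enone (C3=C4–C5=O), via silyl enol ether 19 (not isolated)
Conditions: LiN(i-Pr)2, Me3SiCl, THF, −78 °C; Pd(OAc)2, MeCN, rt
Reagents that add atoms: none
Why: Saegusa–Ito oxidation: kinetic deprotonation takes place at the C4 methylene (C6 is a tertiary ring-fusion carbon), silylation gives 19, and divalent palladium effects dehydrosilylation to the C3=C4 enone.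

Step 11
Reactants: 20 ring A enone
Product: 21 5β-allylic alcohol (hydroxyl on C5 cis to the C6 hydrogen; C3=C4 alkene)
Conditions: LiAlH4, Et2O, −78 °C
Reagents that add atoms: none
Why: 1,2-Reduction by a small hydride: axial attack from the α-face, anti to the axial C6–H, gives the pseudo-equatorial 5β-alcohol; conjugate reduction is disfavoured at the neopentyl C3.

Step 12
Reactants: 21 5β-allylic alcohol; 22 tributyl(iodomethyl)stannane
Product: 23 5β-(tributylstannyl)methyl ether
Conditions: KH, THF, 0 °C → rt
Reagents that add atoms: none
Why: Williamson etherification of the potassium alkoxide with the primary iodide; it places the latent carbanion carbon C12 on the β-oxygen.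

Step 13
Reactants: 23 5β-(tributylstannyl)methyl ether
Product: 25 3β-hydroxymethyl compound (C4=C5 alkene; orthoester on C2), via lithiomethyl ether 24 (not isolated)
Conditions: n-BuLi, THF, −78 → −40 °C
Reagents that add atoms: none
Why: Wittig–Still rearrangement: tin–lithium exchange gives the α-alkoxymethyllithium 24, whose [2,3]-sigmatropic shift is suprafacial on the allyl unit, so the β C5–O bond is exchanged for a β C3–C12 bond, syn to the axial C2 methyl, and the alkene moves to C4=C5. The intramolecular delivery overrides the steric bias that would send an external nucleophile to the α-face.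

Step 14
Reactants: 25 3β-hydroxymethyl compound
Product: 26 3β-carbaldehyde
Conditions: Dess–Martin periodinane, pyridine, CH2Cl2, 0 °C
Reagents that add atoms: none
Why: Buffered Dess–Martin oxidation gives the β,γ-unsaturated aldehyde without base, so C3 is not epimerised and the alkene does not move into conjugation; 26 is used at once.

Step 15
Reactants: 26 3β-carbaldehyde
Product: 27 3β-[(E)-2-iodovinyl] compound
Conditions: CrCl2, CHI3, THF/dioxane, 0 °C → rt
Reagents that add atoms: iodoform, IC(I)I
Why: Takai–Utimoto olefination: the geminal dichromium species formed from CHI3 and divalent chromium adds to the aldehyde and eliminates to the (E)-iodoalkene; the conditions are not basic, which protects the C3 stereocentre.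

Step 16
Reactants: 27 3β-[(E)-2-iodovinyl] compound; 28 (E)-prop-1-enylboronic acid
Product: 29 1-[(1R,2R,4aR,6R,8aS)-1,6-dimethyl-2-[(1E,3E)-penta-1,3-dienyl]-1,2,4a,5,6,7,8,8a-octahydronaphthalen-1-yl]-4-methyl-2,6,7-trioxabicyclo[2.2.2]octane
Conditions: Pd(PPh3)4 (5 mol%), K3PO4, THF/H2O, 50 °C
Reagents that add atoms: none
Why: Suzuki–Miyaura coupling with retention at both alkenyl partners gives the (1E,3E)-diene; the orthoester is stable to aqueous base.

Step 17
Reactants: 29 dienyl orthoester
Product: 30 3-hydroxy-2-(hydroxymethyl)-2-methylpropyl ester of the decalin carboxylic acid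
Conditions: NaHSO4 (0.05 M aq.), DME, 0 °C
Reagents that add atoms: water, O
Why: Mild aqueous acid opens the bicyclic orthoester to the monoester of the triol (orthoester hydrolysis); the diene is not protonated at this acidity.

Step 18
Reactants: 30 triol monoester
Product: 31 [(1R,2R,4aR,6R,8aS)-1,6-dimethyl-2-[(1E,3E)-penta-1,3-dienyl]-1,2,4a,5,6,7,8,8a-octahydronaphthalen-1-yl]methanol
Conditions: LiAlH4, THF, 0 → 50 °C
Reagents that add atoms: none
Why: Hydride reduction of the hindered ester to the primary alcohol with release of the triol; the isolated alkene and the diene are inert to LiAlH4.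

Step 19
Reactants: 31 C1 alcohol
Product: 32 (1R,2R,4aR,6R,8aS)-1,6-dimethyl-2-[(1E,3E)-penta-1,3-dienyl]-1,2,4a,5,6,7,8,8a-octahydronaphthalene-1-carbaldehyde
Conditions: Dess–Martin periodinane, CH2Cl2, rt
Reagents that add atoms: none
Why: Dess–Martin oxidation to an aldehyde that has no α-hydrogen and cannot epimerise.

Step 20
Reactants: 32 C1 aldehyde; 33 S-tert-butyl thioacetate
Product: 34 S-tert-butyl 3-hydroxy-3-(decalinyl)propanethioate (both carbinol epimers)
Conditions: LiN(i-Pr)2, THF, −78 °C (33 first; then 32); aq. NH4Cl
Reagents that add atoms: none
Why: Aldol addition of the lithium enolate of the thioester to the non-enolisable aldehyde; the new carbinol centre is oxidised in the next step, so its configuration does not matter.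

Step 21
Reactants: 34 β-hydroxy thioester
Product: 35 S-tert-butyl 3-oxo-3-(decalinyl)propanethioate
Conditions: Dess–Martin periodinane, CH2Cl2, rt
Reagents that add atoms: none
Why: Oxidation of the β-hydroxy thioester to the β-keto thioester, which sets C1 at its final oxidation state.

Step 22
Reactants: 36 L-threonine methyl ester hydrochloride
Product: 37 methyl O-(tert-butyldimethylsilyl)-L-threoninate
Conditions: t-BuMe2SiCl, imidazole, DMF, rt
Reagents that add atoms: tert-butyldimethylsilyl chloride, CC(C)(C)[Si](C)(C)Cl
Why: Silylation of the secondary hydroxyl (N-silylation is reversed on work-up); the ether blocks β-elimination and O-acylation in the last steps and leaves both stereocentres untouched.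

Step 23
Reactants: 35 β-keto thioester; 37 methyl O-(tert-butyldimethylsilyl)-L-threoninate
Product: 38 methyl N-[3-oxo-3-(decalinyl)propanoyl]-O-(tert-butyldimethylsilyl)-L-threoninate
Conditions: CF3CO2Ag, Et3N, THF, 0 °C → rt
Reagents that add atoms: none
Why: Silver-assisted aminolysis: the thiophilic silver salt activates the thioester, so the amine is acylated at 0 °C without touching the methyl ester or C5′.

Step 24
Reactants: 38 β-ketoamide
Product: 39 O-tert-butyldimethylsilyl ether of the target
Conditions: NaOMe, MeOH, rt, short contact; cold dilute HCl
Reagents that add atoms: none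
Why: Lacey–Dieckmann cyclisation: the β-ketoamide enolate attacks the methyl ester and closes the pyrrolidine-2,4-dione with loss of methanol; the short exposure to methoxide limits epimerisation at C5′.

Step 25
Reactants: 39 silyl ether of the target
Product: 40 (5S)-3-{[(1R,2R,4aR,6R,8aS)-1,6-dimethyl-2-[(1E,3E)-penta-1,3-dienyl]-1,2,4a,5,6,7,8,8a-octahydronaphthalen-1-yl]carbonyl}-4-hydroxy-5-[(1R)-1-hydroxyethyl]-1,5-dihydro-2H-pyrrol-2-one
Conditions: aq. HF, MeCN, 0 °C
Reagents that add atoms: none
Why: Fluoride cleavage of the silyl ether under mildly acidic conditions that leave the diene and the tricarbonyl unit intact.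

## Compound list

("Decalinyl" = (1R,2R,4aR,6R,8aS)-1,6-dimethyl-2-[(1E,3E)-penta-1,3-dienyl]-1,2,4a,5,6,7,8,8a-octahydronaphthalen-1-yl; "OBO" = 4-methyl-2,6,7-trioxabicyclo[2.2.2]octan-1-yl.)

1 | (E)-3-(tert-butyldimethylsilyloxy)-N,N-dimethylbuta-1,3-dien-1-amine | CN(C)/C=C/C(=C)O[Si](C)(C)C(C)(C)C | starting material
2 | methacrolein (2-methylprop-2-enal) | CC(=C)C=O | starting material
3 | 2-(dimethylamino)-1-methyl-4-(tert-butyldimethylsilyloxy)cyclohex-3-ene-1-carbaldehyde, formyl cis to the amino group, quaternary centre as in 5 | C1CC(O[Si](C)(C)C(C)(C)C)=C[C@@H](N(C)C)[C@@]1(C)C=O | intermediate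
4 | [2-(dimethylamino)-1-methyl-4-(tert-butyldimethylsilyloxy)cyclohex-3-en-1-yl]methanol, configuration of 3 | C1CC(O[Si](C)(C)C(C)(C)C)=C[C@@H](N(C)C)[C@@]1(C)CO | intermediate
5 | (S)-4-(hydroxymethyl)-4-methylcyclohex-2-en-1-one | C1CC(=O)C=C[C@@]1(C)CO | intermediate
6 | (S)-1-methyl-4-oxocyclohex-2-ene-1-carboxylic acid | C1CC(=O)C=C[C@@]1(C)C(=O)O | intermediate
7 | (3-methyloxetan-3-yl)methanol | CC1(CO)COC1 | starting material
8 | (3-methyloxetan-3-yl)methyl (S)-1-methyl-4-oxocyclohex-2-ene-1-carboxylate | C1CC(=O)C=C[C@@]1(C)C(=O)OCC2(C)COC2 | intermediate
9 | (S)-4-methyl-4-(4-methyl-2,6,7-trioxabicyclo[2.2.2]octan-1-yl)cyclohex-2-en-1-one | C1CC(=O)C=C[C@@]1(C)C23OCC(C)(CO2)CO3 | intermediate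
10 | allylmagnesium bromide | C=CC[Mg]Br | starting material
11 | 3-iodo-2-methylprop-1-ene | CC(=C)CI | starting material
12 | trimethylsilyl enol ether (C5–OSiMe3, C5=C6) of the 3-allyl ketone, allyl on C11 cis to the C2 methyl | C1CC(O[Si](C)(C)C)=C[C@H](CC=C)[C@@]1(C)C23OCC(C)(CO2)CO3 | intermediate
13 | lithium enolate corresponding to 12 | C1CC([O-])=C[C@H](CC=C)[C@@]1(C)C23OCC(C)(CO2)CO3.[Li+] | intermediate
14 | (2S,3S,4S)-3-allyl-4-methyl-2-(2-methylallyl)-4-(OBO)cyclohexan-1-one (allyl cis to methyl, 2-methylallyl trans to allyl) | C1CC(=O)[C@@H](CC(C)=C)[C@H](CC=C)[C@@]1(C)C23OCC(C)(CO2)CO3 | intermediate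
15 | trans-fused octalone: C5 ketone, C8=C9 alkene with methyl on C8, C2 with β-methyl and α-OBO, 6-H β, 11-H α | C1CC(=O)[C@H]2CC(C)=CC[C@@H]2[C@@]1(C)C34OCC(C)(CO3)CO4 | intermediate
16 | 5α-alcohol of 15 (axial hydroxyl, trans to 6-H) | C1C[C@@H](O)[C@H]2CC(C)=CC[C@@H]2[C@@]1(C)C34OCC(C)(CO3)CO4 | intermediate
17 | saturated 5α-alcohol with 8β (axial) methyl | C1C[C@@H](O)[C@H]2C[C@H](C)CC[C@@H]2[C@@]1(C)C34OCC(C)(CO3)CO4 | intermediate
18 | trans-decalone: C5 ketone, 8β-methyl, OBO on C2 | C1CC(=O)[C@H]2C[C@H](C)CC[C@@H]2[C@@]1(C)C34OCC(C)(CO3)CO4 | intermediate
19 | trimethylsilyl enol ether of 18 (C4=C5) | C1C=C(O[Si](C)(C)C)[C@H]2C[C@H](C)CC[C@@H]2[C@@]1(C)C34OCC(C)(CO3)CO4 | intermediate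
20 | ring A enone: C3=C4–C5=O | C1=CC(=O)[C@H]2C[C@H](C)CC[C@@H]2[C@@]1(C)C34OCC(C)(CO3)CO4 | intermediate
21 | 5β-allylic alcohol (hydroxyl cis to 6-H), C3=C4 | C1=C[C@H](O)[C@H]2C[C@H](C)CC[C@@H]2[C@@]1(C)C34OCC(C)(CO3)CO4 | intermediate
22 | tributyl(iodomethyl)stannane | CCCC[Sn](CCCC)(CCCC)CI | starting material
23 | 5β-(tributylstannyl)methyl ether of 21 | C1=C[C@H](OC[Sn](CCCC)(CCCC)CCCC)[C@H]2C[C@H](C)CC[C@@H]2[C@@]1(C)C34OCC(C)(CO3)CO4 | intermediate
24 | 5β-(lithiomethyl) ether | C1=C[C@H](OC[Li])[C@H]2C[C@H](C)CC[C@@H]2[C@@]1(C)C34OCC(C)(CO3)CO4 | intermediate
25 | 3β-hydroxymethyl compound, C4=C5 alkene, OBO on C2 | OC[C@@H]1C=C[C@H]2C[C@H](C)CC[C@@H]2[C@@]1(C)C34OCC(C)(CO3)CO4 | intermediate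
26 | 3β-carbaldehyde | O=C[C@@H]1C=C[C@H]2C[C@H](C)CC[C@@H]2[C@@]1(C)C34OCC(C)(CO3)CO4 | intermediate
27 | 3β-[(E)-2-iodovinyl] compound | I/C=C/[C@@H]1C=C[C@H]2C[C@H](C)CC[C@@H]2[C@@]1(C)C34OCC(C)(CO3)CO4 | intermediate
28 | (E)-prop-1-enylboronic acid | C/C=C/B(O)O | starting material
29 | 1-(decalinyl)-4-methyl-2,6,7-trioxabicyclo[2.2.2]octane | C/C=C/C=C/[C@@H]1C=C[C@H]2C[C@H](C)CC[C@@H]2[C@@]1(C)C34OCC(C)(CO3)CO4 | intermediate
30 | 3-hydroxy-2-(hydroxymethyl)-2-methylpropyl decalin-1-carboxylate | C/C=C/C=C/[C@@H]1C=C[C@H]2C[C@H](C)CC[C@@H]2[C@@]1(C)C(=O)OCC(C)(CO)CO | intermediate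
31 | (decalinyl)methanol | C/C=C/C=C/[C@@H]1C=C[C@H]2C[C@H](C)CC[C@@H]2[C@@]1(C)CO | intermediate
32 | decalin-1-carbaldehyde (C1 aldehyde) | C/C=C/C=C/[C@@H]1C=C[C@H]2C[C@H](C)CC[C@@H]2[C@@]1(C)C=O | intermediate
33 | S-tert-butyl thioacetate | CC(=O)SC(C)(C)C | starting material
34 | S-tert-butyl 3-hydroxy-3-(decalinyl)propanethioate, both carbinol epimers | C/C=C/C=C/[C@@H]1C=C[C@H]2C[C@H](C)CC[C@@H]2[C@@]1(C)C(O)CC(=O)SC(C)(C)C | intermediate
35 | S-tert-butyl 3-oxo-3-(decalinyl)propanethioate | C/C=C/C=C/[C@@H]1C=C[C@H]2C[C@H](C)CC[C@@H]2[C@@]1(C)C(=O)CC(=O)SC(C)(C)C | intermediate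
36 | L-threonine methyl ester hydrochloride | C[C@@H](O)[C@H](N)C(=O)OC.Cl | starting material
37 | methyl O-(tert-butyldimethylsilyl)-L-threoninate | C[C@@H](O[Si](C)(C)C(C)(C)C)[C@H](N)C(=O)OC | intermediate
38 | methyl N-[3-oxo-3-(decalinyl)propanoyl]-O-(tert-butyldimethylsilyl)-L-threoninate | C/C=C/C=C/[C@@H]1C=C[C@H]2C[C@H](C)CC[C@@H]2[C@@]1(C)C(=O)CC(=O)N[C@@H]([C@@H](C)O[Si](C)(C)C(C)(C)C)C(=O)OC | intermediate
39 | (5S)-3-(decalinylcarbonyl)-4-hydroxy-5-[(1R)-1-(tert-butyldimethylsilyloxy)ethyl]-1,5-dihydro-2H-pyrrol-2-one | C/C=C/C=C/[C@@H]1C=C[C@H]2C[C@H](C)CC[C@@H]2[C@@]1(C)C(=O)C1=C(O)[C@H]([C@@H](C)O[Si](C)(C)C(C)(C)C)NC1=O | intermediate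
40 | (5S)-3-(decalinylcarbonyl)-4-hydroxy-5-[(1R)-1-hydroxyethyl]-1,5-dihydro-2H-pyrrol-2-one | C/C=C/C=C/[C@@H]1C=C[C@H]2C[C@H](C)CC[C@@H]2[C@@]1(C)C(=O)C1=C(O)[C@H]([C@@H](C)O)NC1=O | target

## Step count and least certain steps

Total: 25 steps. Longest linear sequence: 24 steps (steps 1–21 and 23–25); step 22 is a one-step side branch.

Step 5 (key step). The second bond formation is the most likely weak point: the hindered lithium enolate 13 may exchange protons with the product faster than it is alkylated next to the neopentyl C11, which would lead to alkylation at C4 or to double alkylation. Less likely is incomplete face discrimination at C11, whose minor isomer would be removed at 15. Fallback: setting out from 9, the conjugate allylation is kept, but enolate 13 is acylated on oxygen with 2-methylallyl chloroformate to the 2-methylallyl enol carbonate F1. Pd(PPh3)4 (zerovalent palladium) then ionises F1 to a π-allyl/enolate ion pair that recombines at C6 with loss of carbon dioxide (decarboxylative allylation), regiospecifically and trans to the C11 allyl group. This comes back to the route at 14.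

Step 13. The [1,2]-shift or simple protonation of 24 may compete with the [2,3]-shift, because the pseudo-equatorial C5–O bond of the locked ring overlaps only partly with the alkene and the migrating carbon must bond next to a quaternary centre, syn to its axial methyl. Fallback: setting out from 21, phenyl isocyanate and pyridine give the 5β-N-phenylcarbamate F2. After deprotonation with MeLi and complexation with CuI, the dienyl group is transferred from (1E,3E)-penta-1,3-dienyllithium, which is made by t-BuLi exchange from (1E,3E)-1-iodopenta-1,3-diene F3 (itself from (E)-but-2-enal, CHI3 and CrCl2). The transfer takes place within the copper carbamate complex to C3, on the face of the carbamate and with allylic transposition (carbamate-directed syn-SN2′ substitution). This comes back to the route at 29 and bypasses steps 13–16.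

Step 8. Direction by a bishomoallylic alcohol is weaker than by an allylic or homoallylic one, and the orthoester oxygens may bind the iridium centre; the result would be slow conversion or loss of face selectivity. Fallback: setting out from 15, undirected hydrogenation over palladium on carbon in EtOAc relies on substrate control alone (the axial C2 methyl screens the β-face of ring B). It comes back to the route at 18 and omits steps 7 and 9; it makes no compound outside the list (F0).

Step 15. Aldehyde 26 is β,γ-unsaturated with its stereocentre in the α-position, so epimerisation at C3 or migration of the alkene into conjugation can occur. Addition to the hindered carbonyl may also be slow, and chromium salts may attack the orthoester during work-up. Fallback: setting out from 25, the polarity is reversed so that no aldehyde is made at C12. A Mitsunobu reaction with 1-phenyl-1H-tetrazole-5-thiol (PPh3, diisopropyl azodicarboxylate) gives the sulfide F4, and oxidation with n-Pr4N[RuO4] (cat.) and N-methylmorpholine N-oxide gives the sulfone F5. Deprotonation with KN(SiMe3)2 in DME at −60 °C and addition of (E)-but-2-enal forms the C12=C13 alkene by Julia–Kocienski olefination. This comes back to the route at 29.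

Step 1. Enantiofacial control by the hydrogen-bonding catalyst may be incomplete, and every later stereocentre is derived from C2. Fallback: setting out from 6 of insufficient enantiomeric purity, the acid is crystallised as its salt with (S)-1-phenylethylamine, F6 (or with the antipodal amine, whichever gives the less soluble salt of the (S)-acid). Acidification comes back to the route at 6; this is a classical resolution in place of reliance on the catalyst.

## Further compounds

F1 | step 5 | 2-methylallyl enol carbonate of the 3-allyl ketone (C5–O–CO–O–CH2C(CH3)=CH2, C5=C6) | C1CC(OC(=O)OCC(C)=C)=C[C@H](CC=C)[C@@]1(C)C23OCC(C)(CO2)CO3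
F2 | step 13 | 5β-N-phenylcarbamate of 21 | C1=C[C@H](OC(=O)Nc5ccccc5)[C@H]2C[C@H](C)CC[C@@H]2[C@@]1(C)C34OCC(C)(CO3)CO4
F3 | step 13 | (1E,3E)-1-iodopenta-1,3-diene | C/C=C/C=C/I
F0 | step 8 | none | none
F4 | step 15 | 3β-[(1-phenyl-1H-tetrazol-5-yl)sulfanylmethyl] compound | C(Sc5nnnn5c6ccccc6)[C@@H]1C=C[C@H]2C[C@H](C)CC[C@@H]2[C@@]1(C)C34OCC(C)(CO3)CO4
F5 | step 15 | 3β-[(1-phenyl-1H-tetrazol-5-yl)sulfonylmethyl] compound | C(S(=O)(=O)c5nnnn5c6ccccc6)[C@@H]1C=C[C@H]2C[C@H](C)CC[C@@H]2[C@@]1(C)C34OCC(C)(CO3)CO4
F6 | step 1 | (S)-1-phenylethylammonium salt of acid 6 | C1CC(=O)C=C[C@@]1(C)C(=O)O.C[C@H](N)c1ccccc1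
A1 | alternative 1 | trans-fused octalone with C5 ketone, C9=C10 alkene, axial C8 methyl, silyloxymethyl on C2 and 4-methoxybenzyloxymethyl on C3 | COc1ccc(COC[C@@H]2CC(=O)[C@H]3C[C@H](C)C=C[C@@H]3[C@@]2(C)CO[Si](c4ccccc4)(c5ccccc5)C(C)(C)C)cc1
A2 | alternative 1 | open-chain trienone (vinyl ketone C5–C7, (E,E)-diene C11–C8 on quaternary C2) | C=CC(=O)C[C@@H](COCc1ccc(OC)cc1)[C@](C)(CO[Si](c2ccccc2)(c3ccccc3)C(C)(C)C)/C=C/C=C/C
A3 | alternative 2 | octalin aldehyde with C5=C6 alkene, quaternary C2 and C11 set | C1CC=C2C[C@H](C)CC[C@@H]2[C@@]1(C)C=O
A4 | alternative 2 | (R)-5-methyl-1-vinylcyclohexene | C=CC1=CCC[C@@H](C)C1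
A5 | alternative 2 | methacrolein (identical with 2) | CC(=C)C=O
A6 | alternative 3 | ring A acid with axial carboxyl and equatorial 4-methoxybenzyloxymethyl on C2, silyloxymethyl on C3 | CC(C)(C)[Si](C)(C)OC[C@@H]1C=C[C@H]2C[C@H](C)CC[C@@H]2[C@@]1(C(=O)O)COCc3ccc(OC)cc3
A7 | alternative 3 | trans-fused δ-lactone (ring oxygen between C5 and the carboxyl carbon on C2; (E)-3-silyloxyprop-1-enyl on C5; C2 becomes trigonal on enolisation and is left undefined) | O=C1O[C@@H](/C=C/CO[Si](C)(C)C(C)(C)C)[C@H]2C[C@H](C)CC[C@@H]2C1COCc1ccc(OC)cc1
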